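**Retrosynthetic overview**
1. Target 19 ⇒ pentabenzyl ether 18; global hydrogenolysis is the last step.
2. 18 ⇒ enol triflate 14 + 4-benzyloxystyrene 15: a B-alkyl Suzuki–Miyaura coupling makes the C6–CH2 bond, and base in the same flask closes C3a–C4, so the benzene ring (C3a, C4, C5, C6, C7, C7a) is formed last.
3. Enabling feature: the benzene ring of the benzofuran is a resorcinol-type ring in which C7a(–O1), C6 and C4(–OH) are the alternate carbonyl carbons of a poly-β-carbonyl chain C3a–C7a–C7–C6–C5–C4. C6 can therefore be a ketone-derived enol triflate and C3a–H2 the acidic ε-CH2 of a dienoate.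
4. 14 ⇒ trans-γ-lactone 11 (already holds O1, C2, C3, C3a, C7a and both stereocentres) + the dianion of methyl acetoacetate (C4–C7).
5. 11 ⇒ anti-homoallylic alcohol 7 ⇒ (E)-cinnamyl-type boronate 4 + aldehyde 5. Ring order: O-heterocycle first (as the lactone, step 5), benzene ring last (step 8).

Key step: step 8

Assumption: the chiral phosphoric acid in step 3 is taken to show the same sense of induction as with simple aromatic aldehydes, so that (S)-TRIP delivers the (1S)-carbinol; if the sense proves opposite, (R)-TRIP is used and nothing else changes.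

**Step 1**
Reactants: 1 3,5-bis(benzyloxy)benzaldehyde
Product: 2 1,3-bis(benzyloxy)-5-ethenylbenzene
Conditions: Ph3PCH3Br, KOt-Bu, THF, 0 °C → rt
Reagents that add atoms: methyltriphenylphosphonium bromide, C[P+](c1ccccc1)(c1ccccc1)c1ccccc1.[Br-]
Why: Wittig methylenation of a non-enolisable aryl aldehyde with the unstabilised ylide; benzyl ethers are inert to the base.

**Step 2**
Reactants: 2 1,3-bis(benzyloxy)-5-ethenylbenzene; 3 allylboronic acid pinacol ester
Product: 4 2-[(2E)-3-[3,5-bis(benzyloxy)phenyl]prop-2-en-1-yl]-4,4,5,5-tetramethyl-1,3,2-dioxaborolane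
Conditions: second-generation Grubbs catalyst (3 mol %), 3 in excess, CH2Cl2, 40 °C; rapid filtration through silica
Reagents that add atoms: none
Why: Olefin cross-metathesis of a styrene with allyl pinacolboronate releases ethene and should give the conjugated (E)-γ-aryl allylboronate under thermodynamic control; no stereocentre is formed.

**Step 3**
Reactants: 4 2-[(2E)-3-[3,5-bis(benzyloxy)phenyl]prop-2-en-1-yl]-4,4,5,5-tetramethyl-1,3,2-dioxaborolane; 5 2,4-bis(benzyloxy)benzaldehyde
Product: 7 (1S,2R)-1-[2,4-bis(benzyloxy)phenyl]-2-[3,5-bis(benzyloxy)phenyl]but-3-en-1-ol, via pinacol borate ester 6 (not isolated)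
Conditions: (S)-TRIP [(S)-3,3'-bis(2,4,6-triisopropylphenyl)-1,1'-binaphthyl-2,2'-diyl hydrogen phosphate] (5 mol %), 4 Å MS, toluene, −30 °C; aq. NaHCO3 work-up
Reagents that add atoms: none
Why: Chiral-phosphoric-acid-catalysed allylboration through a closed chair (Zimmerman–Traxler) transition state, so the E geometry of 4 becomes the anti (1S,2R) relationship while the catalyst, hydrogen-bonded to a boronate oxygen and the formyl group, selects the aldehyde face and thereby fixes the absolute configuration of both new centres (the future C2 and C3).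

**Step 4**
Reactants: 7 (1S,2R)-1-[2,4-bis(benzyloxy)phenyl]-2-[3,5-bis(benzyloxy)phenyl]but-3-en-1-ol
Product: 9 (1S,2R)-1-[2,4-bis(benzyloxy)phenyl]-2-[3,5-bis(benzyloxy)phenyl]butane-1,4-diol, via bis-borane adduct 8 (not isolated)
Conditions: 9-BBN (2.5 equiv), THF, 0 °C → rt; then 3 M NaOH, 30 % H2O2, 0 °C → rt
Reagents that add atoms: hydrogen peroxide, OO
Why: Anti-Markovnikov hydroboration of the monosubstituted alkene with 9-BBN (the free hydroxyl first becomes its borinate with loss of H2) and alkaline peroxide oxidation with retention give the primary alcohol; the two stereocentres are not involved and the medium stays basic.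

**Step 5**
Reactants: 9 (1S,2R)-1-[2,4-bis(benzyloxy)phenyl]-2-[3,5-bis(benzyloxy)phenyl]butane-1,4-diol
Product: 11 (4R,5S)-5-[2,4-bis(benzyloxy)phenyl]-4-[3,5-bis(benzyloxy)phenyl]oxolan-2-one, via lactol 10 (not isolated)
Conditions: [Cu(MeCN)4]OTf (5 mol %), 2,2'-bipyridine (5 mol %), TEMPO (5 mol %), N-methylimidazole (10 mol %), air, MeCN, rt
Reagents that add atoms: none
Why: Cu/nitroxyl aerobic oxidative lactonisation, in which TEMPO oxidises only the unhindered primary alcohol, the hydroxy aldehyde closes to the lactol and this is oxidised on to the γ-lactone; the neutral medium avoids ionisation of the electron-rich benzylic C–O bond and both centres are retained (trans).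

**Step 6**
Reactants: 11 (4R,5S)-5-[2,4-bis(benzyloxy)phenyl]-4-[3,5-bis(benzyloxy)phenyl]oxolan-2-one
Product: 13 methyl (4E)-4-[(4R,5S)-5-[2,4-bis(benzyloxy)phenyl]-4-[3,5-bis(benzyloxy)phenyl]oxolan-2-ylidene]-3-oxobutanoate, via hydroxy diketo ester 12 (not isolated)
Conditions: methyl acetoacetate, NaH then n-BuLi, THF, 0 °C; 11, −78 → −20 °C; sat. NH4Cl; crude, then PPTS (10 mol %), 4 Å MS, CH2Cl2, rt
Reagents that add atoms: methyl acetoacetate, COC(=O)CC(C)=O
Why: Claisen-type addition of the terminal carbanion of the acetoacetate dianion to the lactone carbonyl gives the ring-opened 3,5-diketo ester (in equilibrium with its hemiketal), and mild acid dehydrates the hemiketal to the conjugated exocyclic vinylogous ester (expected E; the geometry has no bearing on later steps); the two ring stereocentres are untouched.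

**Step 7**
Reactants: 13 methyl (4E)-4-[(4R,5S)-5-[2,4-bis(benzyloxy)phenyl]-4-[3,5-bis(benzyloxy)phenyl]oxolan-2-ylidene]-3-oxobutanoate
Product: 14 methyl (2E,4E)-4-[(4R,5S)-5-[2,4-bis(benzyloxy)phenyl]-4-[3,5-bis(benzyloxy)phenyl]oxolan-2-ylidene]-3-[(trifluoromethanesulfonyl)oxy]but-2-enoate
Conditions: Tf2O (1.5 equiv), 25 % aq. Me4NOH, toluene, 5 °C, short contact time
Reagents that add atoms: trifluoromethanesulfonic anhydride, O=S(=O)(OS(=O)(=O)C(F)(F)F)C(F)(F)F
Why: O-Triflation of the β-keto ester enolate, the only readily enolised site; the non-chelating tetramethylammonium counter-ion should favour the (E)-enol triflate (ester trans to OTf, cis to the ring-bearing arm).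

**Step 8**
Reactants: 14 methyl (2E,4E)-4-[(4R,5S)-5-[2,4-bis(benzyloxy)phenyl]-4-[3,5-bis(benzyloxy)phenyl]oxolan-2-ylidene]-3-[(trifluoromethanesulfonyl)oxy]but-2-enoate; 15 1-(benzyloxy)-4-ethenylbenzene
Product: 18 (2S,3S)-2-[2,4-bis(benzyloxy)phenyl]-3-[3,5-bis(benzyloxy)phenyl]-6-{2-[4-(benzyloxy)phenyl]ethyl}-2,3-dihydro-1-benzofuran-4-ol, via alkylborane 16 (not isolated), via dienoate 17 (not isolated)
Conditions: 15 (1.6 equiv), 9-BBN (1.5 equiv), THF, 0 °C → rt; then 14, PdCl2(dppf)·CH2Cl2 (5 mol %), anhydrous K3PO4 (3 equiv), DMF, 50 °C; then KOt-Bu (4 equiv), 0 °C → rt (warming if needed); sat. NH4Cl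
Reagents that add atoms: none
Why: Proposed new method: the first leg is an ordinary B-alkyl Suzuki–Miyaura coupling (oxidative addition of Pd(0) into the C6–OTf bond of the β-triflyloxy enoate, transmetallation of the primary alkyl group from the phosphate-activated borane 16, reductive elimination with retention of alkene geometry) and makes the C6–CH2 bond; the new part is that KOt-Bu then removes a proton from the only ε-CH2 of dienoate 17 (C3a, allylic to the enol ether) to give an ester trienolate, which forms the C3a–C4 bond, expels methoxide and tautomerises from the cyclohexa-2,4-dienone to the phenoxide of 18. The one ring closed is the benzene ring, by a thermal disrotatory 6π-electrocyclisation of the oxido-triene C3a=C7a–C7=C6–C5=C4(OMe)O– or of the dienylketene that arises from it by E1cB loss of methoxide, which is formally a vinylogous Dieckmann (6-exo-trig) condensation driven by aromatisation. The closest known reaction types are the Stobbe-type benzannulation of hetaryl-substituted dienoic acids to 4-acyloxybenzofurans through a dienylketene and the Michael–Claisen synthesis of resorcinols from (Z)-5-oxo-2-enoates. No stereocentre is created: C2 and C3 are carried unchanged from lactone 11, neither bears an acidic hydrogen, and the transient sp3 centre at C3a disappears on aromatisation. The step needs chemoselective coupling at the vinyl triflate and productive deprotonation at C3a rather than at the phenethyl CH2; the first rests on the fast oxidative addition of the electron-poor triflate, the second on the fact that every other deprotonation is reversible while only the C3a anion can drain irreversibly into the aromatic phenoxide. The geometry of 17 is not critical, because C5=C6 and C7=C7a both gain single-bond character in the trienolate, the (2Z) isomer merely placing the ester beside the ring-closing arm from the outset.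

**Step 9**
Reactants: 18 (2S,3S)-2-[2,4-bis(benzyloxy)phenyl]-3-[3,5-bis(benzyloxy)phenyl]-6-{2-[4-(benzyloxy)phenyl]ethyl}-2,3-dihydro-1-benzofuran-4-ol
Product: 19 4-[(2S,3S)-3-(3,5-dihydroxyphenyl)-4-hydroxy-6-[2-(4-hydroxyphenyl)ethyl]-2,3-dihydro-1-benzofuran-2-yl]benzene-1,3-diol
Conditions: H2 (1 atm), 10 % Pd/C, EtOAc–MeOH, rt, stopped as soon as debenzylation is complete
Reagents that add atoms: none
Why: Hydrogenolysis of the five O-benzyl ethers over Pd/C under neutral conditions, where the cyclic benzylic C2–O1 ether should be cleaved far more slowly than the exocyclic benzyl ethers and neither stereocentre can epimerise.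

**Compound list**
1 | 3,5-bis(benzyloxy)benzaldehyde | O=Cc1cc(OCc2ccccc2)cc(OCc2ccccc2)c1 | starting material
2 | 1,3-bis(benzyloxy)-5-ethenylbenzene | C=Cc1cc(OCc2ccccc2)cc(OCc2ccccc2)c1 | intermediate
3 | allylboronic acid pinacol ester | C=CCB1OC(C)(C)C(C)(C)O1 | starting material
4 | 2-[(2E)-3-[3,5-bis(benzyloxy)phenyl]prop-2-en-1-yl]-4,4,5,5-tetramethyl-1,3,2-dioxaborolane | CC1(C)OB(C/C=C/c2cc(OCc3ccccc3)cc(OCc3ccccc3)c2)OC1(C)C | intermediate
5 | 2,4-bis(benzyloxy)benzaldehyde | O=Cc1ccc(OCc2ccccc2)cc1OCc1ccccc1 | starting material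
6 | 2-{[(1S,2R)-1-[2,4-bis(benzyloxy)phenyl]-2-[3,5-bis(benzyloxy)phenyl]but-3-en-1-yl]oxy}-4,4,5,5-tetramethyl-1,3,2-dioxaborolane | CC1(C)OB(O[C@H](c2ccc(OCc3ccccc3)cc2OCc2ccccc2)[C@H](C=C)c2cc(OCc3ccccc3)cc(OCc3ccccc3)c2)OC1(C)C | intermediate (not isolated)
7 | (1S,2R)-1-[2,4-bis(benzyloxy)phenyl]-2-[3,5-bis(benzyloxy)phenyl]but-3-en-1-ol | O[C@H](c1ccc(OCc2ccccc2)cc1OCc1ccccc1)[C@H](C=C)c1cc(OCc2ccccc2)cc(OCc2ccccc2)c1 | intermediate
8 | 9-{[(1S,2R)-1-[2,4-bis(benzyloxy)phenyl]-2-[3,5-bis(benzyloxy)phenyl]-4-(9-borabicyclo[3.3.1]nonan-9-yl)butyl]oxy}-9-borabicyclo[3.3.1]nonane | B1(O[C@H](c2ccc(OCc3ccccc3)cc2OCc2ccccc2)[C@H](CCB2C3CCCC2CCC3)c2cc(OCc3ccccc3)cc(OCc3ccccc3)c2)C2CCCC1CCC2 | intermediate (not isolated)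
9 | (1S,2R)-1-[2,4-bis(benzyloxy)phenyl]-2-[3,5-bis(benzyloxy)phenyl]butane-1,4-diol | O[C@H](c1ccc(OCc2ccccc2)cc1OCc1ccccc1)[C@H](CCO)c1cc(OCc2ccccc2)cc(OCc2ccccc2)c1 | intermediate
10 | (4R,5S)-5-[2,4-bis(benzyloxy)phenyl]-4-[3,5-bis(benzyloxy)phenyl]oxolan-2-ol (anomer mixture) | OC1C[C@H](c2cc(OCc3ccccc3)cc(OCc3ccccc3)c2)[C@@H](c2ccc(OCc3ccccc3)cc2OCc2ccccc2)O1 | intermediate (not isolated)
11 | (4R,5S)-5-[2,4-bis(benzyloxy)phenyl]-4-[3,5-bis(benzyloxy)phenyl]oxolan-2-one (trans) | O=C1C[C@H](c2cc(OCc3ccccc3)cc(OCc3ccccc3)c2)[C@@H](c2ccc(OCc3ccccc3)cc2OCc2ccccc2)O1 | intermediate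
12 | methyl (7R,8S)-8-[2,4-bis(benzyloxy)phenyl]-7-[3,5-bis(benzyloxy)phenyl]-8-hydroxy-3,5-dioxooctanoate (in equilibrium with its cyclic hemiketal) | COC(=O)CC(=O)CC(=O)C[C@H](c1cc(OCc2ccccc2)cc(OCc2ccccc2)c1)[C@@H](c1ccc(OCc2ccccc2)cc1OCc1ccccc1)O | intermediate (not isolated)
13 | methyl (4E)-4-[(4R,5S)-5-[2,4-bis(benzyloxy)phenyl]-4-[3,5-bis(benzyloxy)phenyl]oxolan-2-ylidene]-3-oxobutanoate | COC(=O)CC(=O)/C=C1\C[C@H](c2cc(OCc3ccccc3)cc(OCc3ccccc3)c2)[C@@H](c2ccc(OCc3ccccc3)cc2OCc2ccccc2)O1 | intermediate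
14 | methyl (2E,4E)-4-[(4R,5S)-5-[2,4-bis(benzyloxy)phenyl]-4-[3,5-bis(benzyloxy)phenyl]oxolan-2-ylidene]-3-[(trifluoromethanesulfonyl)oxy]but-2-enoate | COC(=O)/C=C(OS(=O)(=O)C(F)(F)F)\C=C1/C[C@H](c2cc(OCc3ccccc3)cc(OCc3ccccc3)c2)[C@@H](c2ccc(OCc3ccccc3)cc2OCc2ccccc2)O1 | intermediate
15 | 1-(benzyloxy)-4-ethenylbenzene | C=Cc1ccc(OCc2ccccc2)cc1 | starting material
16 | 9-{2-[4-(benzyloxy)phenyl]ethyl}-9-borabicyclo[3.3.1]nonane | C(Cc1ccc(OCc2ccccc2)cc1)B1C2CCCC1CCC2 | intermediate (not isolated)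
17 | methyl (2Z,4E)-3-{2-[4-(benzyloxy)phenyl]ethyl}-4-[(4R,5S)-5-[2,4-bis(benzyloxy)phenyl]-4-[3,5-bis(benzyloxy)phenyl]oxolan-2-ylidene]but-2-enoate | COC(=O)/C=C(CCc1ccc(OCc2ccccc2)cc1)\C=C1/C[C@H](c2cc(OCc3ccccc3)cc(OCc3ccccc3)c2)[C@@H](c2ccc(OCc3ccccc3)cc2OCc2ccccc2)O1 | intermediate (not isolated)
18 | (2S,3S)-2-[2,4-bis(benzyloxy)phenyl]-3-[3,5-bis(benzyloxy)phenyl]-6-{2-[4-(benzyloxy)phenyl]ethyl}-2,3-dihydro-1-benzofuran-4-ol | C(Oc1ccc(CCc2cc(O)c3c(c2)O[C@H](c2ccc(OCc4ccccc4)cc2OCc2ccccc2)[C@H]3c2cc(OCc3ccccc3)cc(OCc3ccccc3)c2)cc1)c1ccccc1 | intermediate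
19 | 4-[(2S,3S)-3-(3,5-dihydroxyphenyl)-4-hydroxy-6-[2-(4-hydroxyphenyl)ethyl]-2,3-dihydro-1-benzofuran-2-yl]benzene-1,3-diol | Oc1ccc(CCc2cc(O)c3c(c2)O[C@H](c2ccc(O)cc2O)[C@H]3c2cc(O)cc(O)c2)cc1 | target

**Step count**
Total steps: 9. Longest linear sequence: 9 steps (1 → 19); the second fragment 15 is used as purchased.

**Steps most likely to fail, with fallbacks**

Step 8 (proposed new method). The ester trienolate may not close the ring: reprotonation to deconjugated isomers, ester cleavage or decomposition could compete with C3a–C4 bond formation. Fallback with known chemistry: the one-pot sequence is stopped after the coupling stage and dienoate 17 is isolated. Saponification (LiOH, THF–MeOH–H2O) should give (2Z,4E)-3-{2-[4-(benzyloxy)phenyl]ethyl}-4-[(4R,5S)-5-[2,4-bis(benzyloxy)phenyl]-4-[3,5-bis(benzyloxy)phenyl]oxolan-2-ylidene]but-2-enoic acid F1. Heating this acid with Ac2O/NaOAc (Stobbe-type benzannulation: mixed anhydride, dienylketene, 6π-electrocyclisation, O-acetylation) should give (2S,3S)-2-[2,4-bis(benzyloxy)phenyl]-3-[3,5-bis(benzyloxy)phenyl]-6-{2-[4-(benzyloxy)phenyl]ethyl}-2,3-dihydro-1-benzofuran-4-yl acetate F2. Methanolysis (K2CO3, MeOH) returns to 18.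

Step 6. Proton transfer from the lactone α-CH2 to the dianion, or a second addition to the ring-opened ketone, may replace clean mono-acylation. Fallback with inverted polarity, setting out from lactone 11: methylenation with dimethyltitanocene (toluene, 70 °C) should give (2S,3R)-2-[2,4-bis(benzyloxy)phenyl]-3-[3,5-bis(benzyloxy)phenyl]-5-methylideneoxolane F3. C-Acylation of its nucleophilic exocyclic carbon with methyl 3-chloro-3-oxopropanoate and pyridine (CH2Cl2, −40 °C) should give 13 directly, where the route is rejoined.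

Step 9. Over-reduction may occur: hydrogenolytic opening of the cyclic benzylic C2–O1 bond alongside debenzylation. Fallback without hydrogen, setting out from 18: Lewis-acid debenzylation with BCl3 and pentamethylbenzene as cation scavenger (CH2Cl2, −78 °C) should give 19 directly; no new compound is formed (F0).

**Further compounds**
F1 | step 8 | (2Z,4E)-3-{2-[4-(benzyloxy)phenyl]ethyl}-4-[(4R,5S)-5-[2,4-bis(benzyloxy)phenyl]-4-[3,5-bis(benzyloxy)phenyl]oxolan-2-ylidene]but-2-enoic acid | OC(=O)/C=C(CCc1ccc(OCc2ccccc2)cc1)\C=C1/C[C@H](c2cc(OCc3ccccc3)cc(OCc3ccccc3)c2)[C@@H](c2ccc(OCc3ccccc3)cc2OCc2ccccc2)O1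
F2 | step 8 | (2S,3S)-2-[2,4-bis(benzyloxy)phenyl]-3-[3,5-bis(benzyloxy)phenyl]-6-{2-[4-(benzyloxy)phenyl]ethyl}-2,3-dihydro-1-benzofuran-4-yl acetate | C(Oc1ccc(CCc2cc(OC(C)=O)c3c(c2)O[C@H](c2ccc(OCc4ccccc4)cc2OCc2ccccc2)[C@H]3c2cc(OCc3ccccc3)cc(OCc3ccccc3)c2)cc1)c1ccccc1
F3 | step 6 | (2S,3R)-2-[2,4-bis(benzyloxy)phenyl]-3-[3,5-bis(benzyloxy)phenyl]-5-methylideneoxolane | C=C1C[C@H](c2cc(OCc3ccccc3)cc(OCc3ccccc3)c2)[C@@H](c2ccc(OCc3ccccc3)cc2OCc2ccccc2)O1
F0 | step 9 | none | none
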